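- You have to choose what the next run changes: more days on the south-west flask, or a different charge of partner. The flask asked about is that south-west run, followed on to 4.0 d.

| flask | left-handed substrate | right-handed substrate | partner | free catalyst | added ligand | remark | time |
|---|---|---|---|---|---|---|---|
| south-west | 0.25 M | 0.25 M | 1.1 equiv | 0.24 mol% | 0.35 mM | the very flask that is asked about, followed so far |  |
| west | 0.50 M | 0.50 M | 1.1 equiv | 0.24 mol% | 0.35 mM | run made earlier |  |
| flask | 0.25 M | 0.25 M | 1.10 equiv | 0.24 mol% | 0.35 mM |  | 4.0 d |

south-west run (percent of the left-handed substrate and right-handed substrate together charged)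

| time / h | left-handed substrate / % | right-handed substrate / % |
|---|---|---|
| 1.50 | 27.2 | 46.4 |
| 2.50 | 18.8 | 44.7 |
| 4.00 | 12.0 | 43.8 |
| 5.00 | 8.9 | 43.6 |
| 8.00 | 6.1 | 41.7 |
| 12.0 | 4.6 | 41.1 |
| 20.0 | 3.6 | 41.3 |

west run (percent of the left-handed substrate and right-handed substrate together charged)

| time / d | left-handed substrate / % | right-handed substrate / % |
|---|---|---|
| 0.208 | 5.9 | 39.9 |
| 0.333 | 5.0 | 39.7 |
| 0.500 | 5.4 | 39.6 |
| 0.833 | 5.2 | 39.6 |
| 1.25 | 6.0 | 39.7 |
| 1.67 | 5.2 | 40.1 |
| 3.00 | 5.0 | 40.5 |

(readings scatter by 0.3 percentage points)

1. part of the left-handed substrate and right-handed substrate charged together that has reacted at 4.0 d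
2. excess of left-handed product over right-handed product in the product at 4.0 d
3. excess of right-handed substrate over left-handed substrate among what is left of the two at 4.0 d

- Replace the west run's curve by its mean. Over its 7 readings, the part of the two substrates that has reacted averages 54.7 %. The scatter of the readings leaves that mean uncertain by 0.16 percentage points. The west sum of the two substrates at 0.208 d stands 0.54 points from the mean, against a scatter of 0.42 points for one such sum, so a flat line costs little in the west run.
- Now take the stopping conversion, which is the partner charged over the two substrates charged together, if each product takes one partner. In both runs it is 55.0 %, below the whole charge, so the partner is the limiting reagent. The west mean lies 0.30 points below it.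
- The south-west readings at 20.0 h put the reacted part at 55.1 %, close to that flask's stopping conversion. My reckoning for 4.0 d is therefore c = 55.0 %, and you should spend the next run on the partner charge, not on days.
- The forecast gives c = 55.1 %, 68.7 % for eP and 84.4 % for eS, which puts its c 0.1 points above mine. Its ground: “a stopped flask stays stopped”.
- The flask gives c = 55.1 %, eP = 68.3 % and eS = 83.6 %, with c 0.100 points above the stopping conversion and the partner at 0 % of its charge. In this flask the left-handed substrate stands at 3.68 % at 2.00 d and at 3.68 % at 40.0 d.

    free catalyst ⇌ dormant form (K = 0.370, k = 0.0730 /h)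
    free catalyst + left-handed substrate ⇌ catalyst intermediate A (K = 110 /M, k = 11000 /M/h)
    free catalyst + right-handed substrate ⇌ catalyst intermediate B (K = 12.0 /M, k = 8300 /M/h)
    partner + catalyst intermediate A → free catalyst + left-handed product (k = 990 /M/h)
    partner + catalyst intermediate B → free catalyst + right-handed product (k = 380 /M/h)
    free catalyst + added ligand ⇌ idle complex, settled at all times (K = 960 /M)

- The joining of free catalyst and added ligand to idle complex changes neither c nor eP. A neighbouring flask, like this one but charged with 0.660 equiv of partner, has a stopping conversion of 33.0 %. At 4.0 d it holds 0 % of its partner, and it gives c = 33.1 %, with eP = 81.7 % and eS = 40.4 %.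

The readings are simulated for substances that don't exist; scatter was added.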